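**Plan**

- Ring C of the isoflavone is cut at O1–C2 and C2–C3 (C2 comes from DMF dimethyl acetal), which leaves a deoxybenzoin.
- The deoxybenzoin is cut at both bonds to the C4 carbonyl, C4a–C4 and C4–C3, giving a ring A aryl iodide, carbon monoxide and a ring B benzylzinc chloride. This is possible because C4 lies between the fully substituted ring A carbon C4a and the benzylic carbon C3 that carries ring B.
- The three aryl–prenyl bonds are cut last: two on ring A (ortho-lithiation of phloroglucinol tris-MOM ether) and one on ring B (C-prenylation of 4-hydroxybenzaldehyde).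
- Forward: rings A and B are bought as phloroglucinol and 4-hydroxybenzaldehyde and elaborated separately; the two halves are joined through CO; ring C closes last, in the deprotection step.
- Stereochemistry: the target has no stereocentre and no stereogenic double bond, so nothing has to be controlled.

Key step: step 10

Remarks: prenyl = 3-methylbut-2-en-1-yl, MOM = methoxymethyl. The benzylzinc reagent is made as the chloride (LiCl-solvated), because the electron-rich benzyl chloride is easier to handle than the bromide and inserts zinc with little Wurtz coupling. The enaminone is drawn as its E isomer; its geometry is not controlled and does not matter for ring closure.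

**Route**

Step 1
Reactants: 1 phloroglucinol
Product: 2 1,3,5-tris(methoxymethoxy)benzene
Conditions: NaH, MOMCl, DMF, 0 °C to rt
Reagents that add atoms: chloromethyl methyl ether (MOMCl), COCCl
Why: Williamson etherification; the sodium phenoxide should be O-alkylated three times by the hard, very reactive α-chloro ether.

Step 2
Reactants: 2 1,3,5-tris(methoxymethoxy)benzene; 3 prenyl bromide
Product: 5 1,3,5-tris(methoxymethoxy)-2-prenylbenzene, via aryllithium 4 (not isolated)
Conditions: n-BuLi, THF, 0 °C; then 3, −78 °C to rt
Reagents that add atoms: prenyl bromide 3, CC(C)=CCBr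
Why: Directed ortho-metalation; the three equivalent ring C–H bonds each lie between two chelating MOM-oxy groups, and the aryllithium should displace bromide from the primary allylic bromide (SN2), keeping the linear prenyl unit.

Step 3
Reactants: 5 1,3,5-tris(methoxymethoxy)-2-prenylbenzene; 3 prenyl bromide
Product: 7 1,3,5-tris(methoxymethoxy)-2,4-diprenylbenzene, via aryllithium 6 (not isolated)
Conditions: n-BuLi, THF, 0 °C; then 3, −78 °C to rt
Reagents that add atoms: prenyl bromide 3, CC(C)=CCBr
Why: Second directed ortho-metalation at one of the two remaining, equivalent C–H positions (each again between two MOM-oxy groups), which should be kinetically preferred over removal of the benzylic–allylic protons, followed by the same SN2 prenylation.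

Step 4
Reactants: 7 1,3,5-tris(methoxymethoxy)-2,4-diprenylbenzene
Product: 9 2-iodo-1,3,5-tris(methoxymethoxy)-4,6-diprenylbenzene, via aryllithium 8 (not isolated)
Conditions: n-BuLi, THF, 0 °C; then ICH2CH2I, −78 °C to rt
Reagents that add atoms: 1,2-diiodoethane, ICCI
Why: Third directed ortho-metalation at the only ring C–H left, then lithium–iodine exchange with 1,2-diiodoethane (loss of ethene), which places iodine at the future C4a without exposing the prenyl olefins to an electrophilic iodinating agent.

Step 5
Reactants: 10 4-hydroxybenzaldehyde; 3 prenyl bromide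
Product: 11 4-hydroxy-3-prenylbenzaldehyde
Conditions: KOH, H2O, rt; chromatographic removal of the O-prenyl ether and the 3,5-diprenyl compound
Reagents that add atoms: prenyl bromide 3, CC(C)=CCBr
Why: C-alkylation of an ambident phenoxide; in water the oxygen is hydrogen-bonded, so the soft allylic bromide should be attacked in part by the ortho carbon (both ortho positions are equivalent), and modest efficiency is accepted at this first step on cheap materials.

Step 6
Reactants: 11 4-hydroxy-3-prenylbenzaldehyde
Product: 12 4-(methoxymethoxy)-3-prenylbenzaldehyde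
Conditions: MOMCl, i-Pr2NEt, CH2Cl2, 0 °C to rt
Reagents that add atoms: chloromethyl methyl ether (MOMCl), COCCl
Why: O-alkylation of the phenol (MOM protection); the acetal should survive hydride, zinc and palladium chemistry and leave in the same acid step as the ring A acetals.

Step 7
Reactants: 12 4-(methoxymethoxy)-3-prenylbenzaldehyde
Product: 13 [4-(methoxymethoxy)-3-prenylphenyl]methanol
Conditions: NaBH4, MeOH, 0 °C
Reagents that add atoms: none
Why: Chemoselective hydride reduction of the aromatic aldehyde; acetal and trisubstituted olefin are inert to NaBH4.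

Step 8
Reactants: 13 [4-(methoxymethoxy)-3-prenylphenyl]methanol
Product: 15 4-(chloromethyl)-1-(methoxymethoxy)-2-prenylbenzene, via benzyl mesylate 14 (not isolated)
Conditions: MsCl, Et3N, CH2Cl2, 0 °C to rt; used without storage
Reagents that add atoms: methanesulfonyl chloride, CS(=O)(=O)Cl
Why: Sulfonylation followed by in situ nucleophilic substitution; the para-alkoxybenzyl mesylate ionises easily and should be displaced by the chloride of the triethylammonium chloride formed alongside, under amine-buffered conditions that spare acetal and olefin.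

Step 9
Reactants: 15 4-(chloromethyl)-1-(methoxymethoxy)-2-prenylbenzene
Product: 16 [4-(methoxymethoxy)-3-prenylbenzyl]zinc chloride (LiCl-solvated THF solution, titrated and used directly)
Conditions: Zn dust (activated with BrCH2CH2Br and Me3SiCl), LiCl, THF, 25 °C
Reagents that add atoms: zinc, [Zn]
Why: Direct oxidative insertion of zinc into the benzylic C–Cl bond, promoted by LiCl, the established way to functionalised benzylzinc chlorides with little Wurtz homocoupling; ether, acetal and olefin are tolerated.

Step 10
Reactants: 9 2-iodo-1,3,5-tris(methoxymethoxy)-4,6-diprenylbenzene; 16 [4-(methoxymethoxy)-3-prenylbenzyl]zinc chloride; 17 carbon monoxide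
Product: 18 2-[4-(methoxymethoxy)-3-prenylphenyl]-1-[2,4,6-tris(methoxymethoxy)-3,5-diprenylphenyl]ethan-1-one
Conditions: Pd(PPh3)4 (5 mol%), CO (1 atm, balloon), THF, 50 °C; 16 (1.5 equiv) added slowly by syringe pump
Reagents that add atoms: carbon monoxide 17, [C-]#[O+]
Why: Oxidative addition of the C–I bond of 9 to zerovalent palladium gives an arylpalladium iodide flanked by two MOM-oxy groups; migratory insertion of CO converts it into the aroylpalladium species, and transmetalation from 16 followed by reductive elimination should forge C4a–C4 and C4–C3 of the future isoflavone in one operation. This is a carbonylative Negishi coupling, the reaction type known for aryl iodides with alkyl- and benzylzinc halides under Pd(PPh3)4 and one atmosphere of CO. No ring closes and no stereocentre is formed. The selectivity needed is CO insertion ahead of direct aryl–benzyl coupling: the two ortho substituents slow transmetalation at the crowded arylpalladium stage while insertion relieves that crowding, and slow addition of 16 under CO keeps the zinc reagent scarce until the acyl complex has formed. The site of acylation is fixed by the iodine, and the neutral medium should leave the three trisubstituted olefins and the four acetals untouched.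

Step 11
Reactants: 18 2-[4-(methoxymethoxy)-3-prenylphenyl]-1-[2,4,6-tris(methoxymethoxy)-3,5-diprenylphenyl]ethan-1-one
Product: 19 (E)-3-(dimethylamino)-2-[4-(methoxymethoxy)-3-prenylphenyl]-1-[2,4,6-tris(methoxymethoxy)-3,5-diprenylphenyl]prop-2-en-1-one
Conditions: Me2NCH(OMe)2, toluene, 100 °C
Reagents that add atoms: N,N-dimethylformamide dimethyl acetal, COC(OC)N(C)C
Why: Enaminone formation; the methylene between the ketone and ring B is the only acidic site and should condense with the amide acetal with loss of two methanol, delivering C2 as a vinylogous amide under neutral, anhydrous conditions.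

Step 12
Reactants: 19 (E)-3-(dimethylamino)-2-[4-(methoxymethoxy)-3-prenylphenyl]-1-[2,4,6-tris(methoxymethoxy)-3,5-diprenylphenyl]prop-2-en-1-one
Product: 21 euchrenone b1, via tetraphenol enaminone 20 (not isolated)
Conditions: HCl (1.25 M in MeOH), THF/MeOH, 0 °C to rt
Reagents that add atoms: none
Why: Acid-catalysed transacetalisation to methanol should free the four phenols, and a phenol ortho to the ketone then attacks the iminium-activated β-carbon (oxa-Michael addition–elimination, 6-endo-trig, loss of dimethylamine) to close ring C; the two ortho phenols are equivalent, so only one chromone can form, and dilute acid near room temperature is chosen to keep the prenyl groups from cyclising onto neighbouring phenols.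

**Compound list**

1 | phloroglucinol | Oc1cc(O)cc(O)c1 | starting material
2 | 1,3,5-tris(methoxymethoxy)benzene | COCOc1cc(OCOC)cc(OCOC)c1 | intermediate
3 | prenyl bromide (1-bromo-3-methylbut-2-ene) | CC(C)=CCBr | starting material
4 | [2,4,6-tris(methoxymethoxy)phenyl]lithium | [Li]c1c(OCOC)cc(OCOC)cc1OCOC | intermediate
5 | 1,3,5-tris(methoxymethoxy)-2-(3-methylbut-2-en-1-yl)benzene | COCOc1cc(OCOC)c(CC=C(C)C)c(OCOC)c1 | intermediate
6 | [2,4,6-tris(methoxymethoxy)-3-(3-methylbut-2-en-1-yl)phenyl]lithium | [Li]c1c(OCOC)cc(OCOC)c(CC=C(C)C)c1OCOC | intermediate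
7 | 1,3,5-tris(methoxymethoxy)-2,4-bis(3-methylbut-2-en-1-yl)benzene | COCOc1cc(OCOC)c(CC=C(C)C)c(OCOC)c1CC=C(C)C | intermediate
8 | [2,4,6-tris(methoxymethoxy)-3,5-bis(3-methylbut-2-en-1-yl)phenyl]lithium | [Li]c1c(OCOC)c(CC=C(C)C)c(OCOC)c(CC=C(C)C)c1OCOC | intermediate
9 | 2-iodo-1,3,5-tris(methoxymethoxy)-4,6-bis(3-methylbut-2-en-1-yl)benzene | COCOc1c(I)c(OCOC)c(CC=C(C)C)c(OCOC)c1CC=C(C)C | intermediate
10 | 4-hydroxybenzaldehyde | O=Cc1ccc(O)cc1 | starting material
11 | 4-hydroxy-3-(3-methylbut-2-en-1-yl)benzaldehyde | CC(C)=CCc1cc(C=O)ccc1O | intermediate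
12 | 4-(methoxymethoxy)-3-(3-methylbut-2-en-1-yl)benzaldehyde | COCOc1ccc(C=O)cc1CC=C(C)C | intermediate
13 | [4-(methoxymethoxy)-3-(3-methylbut-2-en-1-yl)phenyl]methanol | COCOc1ccc(CO)cc1CC=C(C)C | intermediate
14 | 4-(methoxymethoxy)-3-(3-methylbut-2-en-1-yl)benzyl methanesulfonate | COCOc1ccc(COS(C)(=O)=O)cc1CC=C(C)C | intermediate
15 | 4-(chloromethyl)-1-(methoxymethoxy)-2-(3-methylbut-2-en-1-yl)benzene | COCOc1ccc(CCl)cc1CC=C(C)C | intermediate
16 | [4-(methoxymethoxy)-3-(3-methylbut-2-en-1-yl)benzyl]zinc chloride | COCOc1ccc(C[Zn]Cl)cc1CC=C(C)C | intermediate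
17 | carbon monoxide | [C-]#[O+] | starting material
18 | 2-[4-(methoxymethoxy)-3-(3-methylbut-2-en-1-yl)phenyl]-1-[2,4,6-tris(methoxymethoxy)-3,5-bis(3-methylbut-2-en-1-yl)phenyl]ethan-1-one | COCOc1ccc(CC(=O)c2c(OCOC)c(CC=C(C)C)c(OCOC)c(CC=C(C)C)c2OCOC)cc1CC=C(C)C | intermediate
19 | (E)-3-(dimethylamino)-2-[4-(methoxymethoxy)-3-(3-methylbut-2-en-1-yl)phenyl]-1-[2,4,6-tris(methoxymethoxy)-3,5-bis(3-methylbut-2-en-1-yl)phenyl]prop-2-en-1-one | CN(C)/C=C(/C(=O)c1c(OCOC)c(CC=C(C)C)c(OCOC)c(CC=C(C)C)c1OCOC)c1ccc(OCOC)c(CC=C(C)C)c1 | intermediate
20 | (E)-3-(dimethylamino)-2-[4-hydroxy-3-(3-methylbut-2-en-1-yl)phenyl]-1-[2,4,6-trihydroxy-3,5-bis(3-methylbut-2-en-1-yl)phenyl]prop-2-en-1-one | CN(C)/C=C(/C(=O)c1c(O)c(CC=C(C)C)c(O)c(CC=C(C)C)c1O)c1ccc(O)c(CC=C(C)C)c1 | intermediate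
21 | euchrenone b1, 5,7-dihydroxy-3-[4-hydroxy-3-(3-methylbut-2-en-1-yl)phenyl]-6,8-bis(3-methylbut-2-en-1-yl)-4H-chromen-4-one | CC(C)=CCc1cc(-c2coc3c(CC=C(C)C)c(O)c(CC=C(C)C)c(O)c3c2=O)ccc1O | target

**Step count**

Total: 12 steps. Longest linear sequence: 8 steps (steps 5–9, then 10–12, from 4-hydroxybenzaldehyde). The ring A branch contributes 4 steps before the junction.

**Steps most likely to fail**

Step 10. Transmetalation may overtake CO insertion at the arylpalladium iodide, giving direct aryl–benzyl coupling. Oxidative addition at the crowded, electron-rich C–I bond may stall when palladium is saturated with CO. The zinc reagent may also be consumed by homocoupling. The fallback brings in the carbonyl carbon as a formyl group and forms the C4–C3 bond by polar addition; it sets out from 7 (and uses 16) and comes back at 18. Lithiation of 7 as in step 4 (n-BuLi, THF, 0 °C, aryllithium 8) and quenching with DMF should give 2,4,6-tris(methoxymethoxy)-3,5-diprenylbenzaldehyde F1. Addition of the benzylzinc chloride 16 to F1 (THF, 25 °C, MgCl2 as activator if needed) should give racemic 2-[4-(methoxymethoxy)-3-prenylphenyl]-1-[2,4,6-tris(methoxymethoxy)-3,5-diprenylphenyl]ethan-1-ol F2. Oxidation of F2 with Dess–Martin periodinane in CH2Cl2 at rt then gives 18.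

Step 12. A phenol may add to its neighbouring prenyl olefin under acid (closure to a dimethylchroman), HCl or methanol may add across the olefins, or acetal cleavage may remain incomplete if the acid is kept mild enough to avoid these. The fallback separates deprotection from ring closure and runs both without protic mineral acid; it sets out from 18 and comes back at 21. ZnBr2 and n-PrSH in CH2Cl2 at 0 °C (thiol-assisted Lewis-acid acetal cleavage, complete within minutes) should remove the four MOM groups and give 1-(2,4,6-trihydroxy-3,5-diprenylphenyl)-2-(4-hydroxy-3-prenylphenyl)ethan-1-one F3. Treatment of F3 with DMF dimethyl acetal in THF (rt to 50 °C) should form the enaminone 20, which closes to 21 with loss of dimethylamine on standing or on silica.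

Step 5. O-alkylation and a second C-alkylation may outrun mono-ortho C-alkylation, so that little of the wanted phenol is formed and the separation becomes wasteful. The fallback delivers the prenyl group intramolecularly; it sets out from 10 and comes back at 11. O-alkylation of 10 with 3-chloro-3-methylbut-1-yne (DBU, CuCl2 cat., MeCN, 0 °C) should give 4-(2-methylbut-3-yn-2-yloxy)benzaldehyde F4. Semi-hydrogenation (H2, Lindlar catalyst, Pd on CaCO3 poisoned with Pb(OAc)2, quinoline, EtOAc) should give 4-(2-methylbut-3-en-2-yloxy)benzaldehyde F5. Heating F5 (N,N-diethylaniline, about 130 °C) triggers the aromatic Claisen rearrangement, which places the linear prenyl group on the ortho carbon and gives 11.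

**Further compounds**

F1 | step 10 | 2,4,6-tris(methoxymethoxy)-3,5-bis(3-methylbut-2-en-1-yl)benzaldehyde | COCOc1c(C=O)c(OCOC)c(CC=C(C)C)c(OCOC)c1CC=C(C)C
F2 | step 10 | racemic 2-[4-(methoxymethoxy)-3-(3-methylbut-2-en-1-yl)phenyl]-1-[2,4,6-tris(methoxymethoxy)-3,5-bis(3-methylbut-2-en-1-yl)phenyl]ethan-1-ol | COCOc1ccc(CC(O)c2c(OCOC)c(CC=C(C)C)c(OCOC)c(CC=C(C)C)c2OCOC)cc1CC=C(C)C
F3 | step 12 | 2-[4-hydroxy-3-(3-methylbut-2-en-1-yl)phenyl]-1-[2,4,6-trihydroxy-3,5-bis(3-methylbut-2-en-1-yl)phenyl]ethan-1-one | CC(C)=CCc1cc(CC(=O)c2c(O)c(CC=C(C)C)c(O)c(CC=C(C)C)c2O)ccc1O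
F4 | step 5 | 4-(2-methylbut-3-yn-2-yloxy)benzaldehyde | C#CC(C)(C)Oc1ccc(C=O)cc1
F5 | step 5 | 4-(2-methylbut-3-en-2-yloxy)benzaldehyde | C=CC(C)(C)Oc1ccc(C=O)cc1
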